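**The pitfall.** I nearly called the rate of making target second order in catalyst, since that rate carries c(catalyst) and catalyst also makes the open intermediate. But the question stands at a fixed conversion, not at a fixed time.

substrate 0.050 M; coupling partner 0.800 equiv; capture agent 1.00 mM; catalyst 2.8 mol%; added ligand 0.98 mM

- apparent order in coupling partner when 5.0% of the substrate are converted (percent change of the rate of making target for one percent more coupling partner charged)
- apparent order in catalyst when 5.0% of the substrate are converted (percent change of the rate of making target for one percent more catalyst charged)

**In the flask.** I reckoned 1.40 mM of catalyst against 0.98 mM of added ligand. With 1600 M⁻¹, the balance left c(catalyst) at 0.839 mM, and the rest sat as idle complex, an off-cycle form.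

**On arrival.** This flask reaches 5.0% conversion after 1.09 min. The coupling rate per open intermediate at charged partner and free catalyst, times that span, was 0.0476, much less than 1. So I took c(open intermediate) as set by conversion, and more catalyst merely arrives there sooner. That removed one catalyst factor and put the order in coupling partner just under 1.

**Do not touch.** The remaining factor is c(catalyst), and its response came to 1.30. This is the free-catalyst lever, the percent change of c(catalyst) for one percent more catalyst charged. That lever holds the charge of added ligand at 0.98 mM while catalyst rises, so it is this charge that I would leave as it stands.

**The forecast.** It gave 0.98 (0.95 to 1) for coupling partner and 1.3 (1.24 to 1.36) for catalyst, holding that “adding catalyst raises free catalyst disproportionately”.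

**The result.** The simulation gave 0.98 and 1.3.

    substrate + catalyst → catalyst + open intermediate (k1 = 56 M⁻¹ min⁻¹)
    coupling partner + catalyst + open intermediate → catalyst + target (k2 = 1300 M⁻² min⁻¹)
    catalyst + added ligand ⇌ idle complex, settled at all times (K3 = 1600 M⁻¹)
    open intermediate + capture agent → trapped intermediate (k4 = 4.8 M⁻¹ min⁻¹)

**The comparison.** In this flask at 14.3 min, the open intermediate had a half-life of 19 min by coupling against 5.1 h by capture, so coupling used it 16 times faster than capture did. The lever of 1.30 belongs to free catalyst at 59.9% of the charge, and this flask held catalyst at 59.9% after 8.00 min and 59.9% after 80.0 min, with idle complex at 40.1%.

The constants are assumed, and the outcome is calculated.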